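The benzo ring of the chromanone carries the ring oxygen O1 (on C8a) and the ketone carbon C4 (on C4a) on neighbouring carbons. Both are delivered in one operation to the triple bond of an aryne, methyl 2-chloro-3,4-didehydrobenzoate, by the potassium alkoxide of an enantiopure β-hydroxy Weinreb amide: O-arylation at C8a, then closure of the pyranone ring by attack of the C4a carbanion on the amide carbonyl (C4–C4a bond). The chlorine beside the triple bond (future C5) fixes the regiochemistry and is removed afterwards. The precursors are an o-silylaryl triflate and an open-chain hydroxy amide whose C2 stereocentre comes from Sharpless epoxidation of farnesol.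

Key step: step 7

Remark: C2 of the target is (S) (CIP order O1 > C3 > side-chain CH2 > CH3); this corresponds to the (2S,3S)-epoxide of farnesol, which is taken to be the enantiomer formed with L-(+)-tartrate.

Step 1
Reactants: 1 (2E,6E)-farnesol
Product: 2 (2S,3S)-2,3-epoxyfarnesol
Conditions: Ti(OiPr)4 (10 mol %), L-(+)-diethyl tartrate (12 mol %), t-BuOOH (2 equiv), 4 Å molecular sieves, CH2Cl2, −20 °C
Reagents that add atoms: tert-butyl hydroperoxide, CC(C)(C)OO
Why: Katsuki–Sharpless asymmetric epoxidation: the allylic hydroxyl binds the titanium tartrate complex, so only the 2,3-alkene reacts and L-(+)-tartrate directs oxygen to the face that gives the (2S,3S)-epoxide, whose C3 becomes C2 of the target.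

Step 2
Reactants: 2 (2S,3S)-2,3-epoxyfarnesol
Product: 3 (3S,6E)-3,7,11-trimethyldodeca-6,10-diene-1,3-diol
Conditions: NaAlH2(OCH2CH2OMe)2, THF, 0 °C to rt; aq. KNaC4H4O6
Reagents that add atoms: none
Why: Hydroxyl-directed reductive opening of a 2,3-epoxy alcohol: the alkoxyaluminate delivers hydride intramolecularly to C2, the less substituted carbon, so the 1,3-diol should form with the C3–O bond and its configuration untouched.

Step 3
Reactants: 3 (3S,6E)-3,7,11-trimethyldodeca-6,10-diene-1,3-diol
Product: 5 (3S,6E)-3-hydroxy-3,7,11-trimethyldodeca-6,10-dienoic acid, via hydroxy aldehyde 4 (not isolated)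
Conditions: TEMPO (20 mol %), PhI(OAc)2 (2.2 equiv), MeCN/H2O 1:1, 0 °C to rt
Reagents that add atoms: water, O
Why: Oxoammonium-catalysed (TEMPO/PhI(OAc)2) oxidation of the primary alcohol through aldehyde 4 and its hydrate to the acid; the tertiary alcohol cannot be oxidised and isolated trisubstituted alkenes are normally tolerated.

Step 4
Reactants: 5 (3S,6E)-3-hydroxy-3,7,11-trimethyldodeca-6,10-dienoic acid
Product: 6 (3S,6E)-3-hydroxy-N-methoxy-N,3,7,11-tetramethyldodeca-6,10-dienamide
Conditions: MeNHOMe·HCl, EDC·HCl, HOBt, i-Pr2NEt, CH2Cl2, 0 °C to rt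
Reagents that add atoms: N,O-dimethylhydroxylamine hydrochloride, CNOC.Cl
Why: Carbodiimide amide coupling through the HOBt active ester; the hindered tertiary hydroxyl does not compete with the amine and the stereocentre is not involved.

Step 5
Reactants: 7 methyl 2-chloro-3-hydroxybenzoate
Product: 8 methyl 4-bromo-2-chloro-3-hydroxybenzoate
Conditions: NBS (1.0 equiv), i-Pr2NH (10 mol %), CH2Cl2, 0 °C
Reagents that add atoms: N-bromosuccinimide, O=C1CCC(=O)N1Br
Why: Amine-mediated ortho-selective electrophilic bromination of a phenol (the N-bromoamine is delivered by hydrogen bonding to the hydroxyl); C4 is the only free ortho position and the para position C6 is shielded by the neighbouring ester.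

Step 6
Reactants: 8 methyl 4-bromo-2-chloro-3-hydroxybenzoate
Product: 12 methyl 2-chloro-3-[(trifluoromethanesulfonyl)oxy]-4-(trimethylsilyl)benzoate, via trimethylsilyl ether 9 (not isolated), via aryllithium 10 (not isolated), via lithium phenoxide 11 (not isolated)
Conditions: (Me3Si)2NH, THF, 70 °C, then evaporate; n-BuLi, THF, −100 to −78 °C; Tf2O, −78 °C
Reagents that add atoms: hexamethyldisilazane, C[Si](C)(C)N[Si](C)(C)C; trifluoromethanesulfonic anhydride, O=S(=O)(C(F)(F)F)OS(=O)(=O)C(F)(F)F
Why: Standard o-silylaryl triflate synthesis by O-silylation, bromine–lithium exchange, retro-Brook 1,3-shift of silicon from oxygen to carbon and triflation of the phenoxide; at −100 °C the exchange and the intramolecular silyl shift should outrun addition to the methyl ester, and the aryl chloride does not exchange.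

Step 7
Reactants: 6 (3S,6E)-3-hydroxy-N-methoxy-N,3,7,11-tetramethyldodeca-6,10-dienamide; 12 methyl 2-chloro-3-[(trifluoromethanesulfonyl)oxy]-4-(trimethylsilyl)benzoate
Product: 17 methyl (2S)-5-chloro-2-[(3E)-4,8-dimethylnona-3,7-dien-1-yl]-2-methyl-4-oxo-3,4-dihydro-2H-chromene-6-carboxylate, via potassium alkoxide 13 (not isolated), via aryne 14 (not isolated), via aryl carbanion 15 (not isolated), via tetrahedral adduct 16 (not isolated)
Conditions: KH (1.05 equiv), THF, 0 °C; then 12 (1.5 equiv), KF, 18-crown-6, THF, −20 to 0 °C; then pH 7 aqueous buffer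
Reagents that add atoms: none
Why: Proposed new method: fluoride at silicon expels triflate from 12 to give aryne 14, the proton-free alkoxide 13 adds through oxygen to the aryne carbon remote from chlorine (future C8a), and the resulting carbanion 15 at future C4a attacks the tethered Weinreb amide carbonyl to form the C4–C4a bond, the adduct 16 surviving until aqueous work-up releases the ketone. The closest known reaction type is the tandem aryne O-arylation/intramolecular acyl substitution of salicylates that gives xanthones, here transferred from a phenoxide to an aliphatic tertiary alkoxide with an amide as acyl acceptor. The pyranone ring closes in 6-exo-trig mode. No stereocentre is created in the product (C4 of 16 is lost on hydrolysis), and C2 is untouched because the new bond is made at its oxygen, so the configuration from step 1 is retained. The step needs O-attack para to the ester, which is secured by the chlorine beside the triple bond: its inductive polarisation and distortion of the aryne make the remote carbon the electrophilic one and place the carbanion next to chlorine, as with 3-chloro- and 3-methoxybenzyne, and the bulk of the alkoxide and the 4-ester act in the same sense. Ring closure must outrun protonation, enolate C-arylation and retro-aldol cleavage, for which the KH-generated alkoxide (no proton source), the low temperature and the weakly acidic Weinreb amide are chosen.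

Step 8
Reactants: 17 methyl (2S)-5-chloro-2-[(3E)-4,8-dimethylnona-3,7-dien-1-yl]-2-methyl-4-oxo-3,4-dihydro-2H-chromene-6-carboxylate
Product: 18 methyl (2S)-2-[(3E)-4,8-dimethylnona-3,7-dien-1-yl]-2-methyl-4-oxo-3,4-dihydro-2H-chromene-6-carboxylate
Conditions: Pd(OAc)2 (5 mol %), P(t-Bu)3·HBF4 (10 mol %), HCO2Na (3 equiv), DMF, 80 °C
Reagents that add atoms: none
Why: Palladium-catalysed formate hydrodechlorination: zerovalent palladium inserts into the C5–Cl bond, which is activated by the ortho ketone and ester, formate delivers hydride with loss of CO2 and reductive elimination gives C5–H, while ketone, ester and isolated trisubstituted alkenes should survive the weakly basic medium.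

Step 9
Reactants: 18 methyl (2S)-2-[(3E)-4,8-dimethylnona-3,7-dien-1-yl]-2-methyl-4-oxo-3,4-dihydro-2H-chromene-6-carboxylate
Product: 19 (2S)-2-[(3E)-4,8-dimethylnona-3,7-dien-1-yl]-2-methyl-4-oxo-3,4-dihydro-2H-chromene-6-carboxylic acid
Conditions: Me3SnOH (5 equiv), 1,2-dichloroethane, 80 °C; then cold dilute aq. HCl
Reagents that add atoms: trimethyltin hydroxide, C[Sn](C)(C)O
Why: Trimethyltin hydroxide hydrolysis of a methyl ester under near-neutral conditions, chosen because hydroxide or alkoxide could open the chromanone by retro-oxa-Michael reaction and erode the C2 configuration.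

Compound list
1 | (2E,6E)-farnesol | CC(C)=CCC/C(C)=C/CC/C(C)=C/CO | starting material
2 | (2S,3S)-2,3-epoxyfarnesol, [(2S,3S)-3-[(3E)-4,8-dimethylnona-3,7-dien-1-yl]-3-methyloxiran-2-yl]methanol | CC(C)=CCC/C(C)=C/CC[C@]1(C)O[C@H]1CO | intermediate
3 | (3S,6E)-3,7,11-trimethyldodeca-6,10-diene-1,3-diol | CC(C)=CCC/C(C)=C/CC[C@](C)(O)CCO | intermediate
4 | (3S,6E)-3-hydroxy-3,7,11-trimethyldodeca-6,10-dienal | CC(C)=CCC/C(C)=C/CC[C@](C)(O)CC=O | intermediate (not isolated)
5 | (3S,6E)-3-hydroxy-3,7,11-trimethyldodeca-6,10-dienoic acid | CC(C)=CCC/C(C)=C/CC[C@](C)(O)CC(=O)O | intermediate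
6 | (3S,6E)-3-hydroxy-N-methoxy-N,3,7,11-tetramethyldodeca-6,10-dienamide | CC(C)=CCC/C(C)=C/CC[C@](C)(O)CC(=O)N(C)OC | intermediate
7 | methyl 2-chloro-3-hydroxybenzoate | COC(=O)c1cccc(O)c1Cl | starting material
8 | methyl 4-bromo-2-chloro-3-hydroxybenzoate | COC(=O)c1ccc(Br)c(O)c1Cl | intermediate
9 | methyl 4-bromo-2-chloro-3-[(trimethylsilyl)oxy]benzoate | COC(=O)c1ccc(Br)c(O[Si](C)(C)C)c1Cl | intermediate (not isolated)
10 | methyl 2-chloro-4-lithio-3-[(trimethylsilyl)oxy]benzoate | COC(=O)c1ccc([Li])c(O[Si](C)(C)C)c1Cl | intermediate (not isolated)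
11 | lithium 2-chloro-3-(methoxycarbonyl)-6-(trimethylsilyl)phenoxide | COC(=O)c1ccc([Si](C)(C)C)c([O-])c1Cl.[Li+] | intermediate (not isolated)
12 | methyl 2-chloro-3-[(trifluoromethanesulfonyl)oxy]-4-(trimethylsilyl)benzoate | COC(=O)c1ccc([Si](C)(C)C)c(OS(=O)(=O)C(F)(F)F)c1Cl | intermediate
13 | potassium (3S,6E)-1-[methoxy(methyl)amino]-3,7,11-trimethyl-1-oxododeca-6,10-dien-3-olate | CC(C)=CCC/C(C)=C/CC[C@](C)([O-])CC(=O)N(C)OC.[K+] | intermediate (not isolated)
14 | methyl 2-chloro-3,4-didehydrobenzoate (aryne) | COC(=O)C1=C(Cl)C#CC=C1 | intermediate (not isolated)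
15 | potassium 2-chloro-3-(methoxycarbonyl)-6-{[(3S,6E)-1-[methoxy(methyl)amino]-3,7,11-trimethyl-1-oxododeca-6,10-dien-3-yl]oxy}benzenide | CC(C)=CCC/C(C)=C/CC[C@@](C)(CC(=O)N(C)OC)Oc1ccc(C(=O)OC)c(Cl)[c-]1.[K+] | intermediate (not isolated)
16 | potassium (2S)-5-chloro-2-[(3E)-4,8-dimethylnona-3,7-dien-1-yl]-4-[methoxy(methyl)amino]-6-(methoxycarbonyl)-2-methyl-3,4-dihydro-2H-chromen-4-olate (C4 epimers) | CC(C)=CCC/C(C)=C/CC[C@@]1(C)CC([O-])(N(C)OC)c2c(Cl)c(C(=O)OC)ccc2O1.[K+] | intermediate (not isolated)
17 | methyl (2S)-5-chloro-2-[(3E)-4,8-dimethylnona-3,7-dien-1-yl]-2-methyl-4-oxo-3,4-dihydro-2H-chromene-6-carboxylate | CC(C)=CCC/C(C)=C/CC[C@@]1(C)CC(=O)c2c(Cl)c(C(=O)OC)ccc2O1 | intermediate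
18 | methyl (2S)-2-[(3E)-4,8-dimethylnona-3,7-dien-1-yl]-2-methyl-4-oxo-3,4-dihydro-2H-chromene-6-carboxylate | CC(C)=CCC/C(C)=C/CC[C@@]1(C)CC(=O)c2cc(C(=O)OC)ccc2O1 | intermediate
19 | (2S)-2-[(3E)-4,8-dimethylnona-3,7-dien-1-yl]-2-methyl-4-oxo-3,4-dihydro-2H-chromene-6-carboxylic acid | CC(C)=CCC/C(C)=C/CC[C@@]1(C)CC(=O)c2cc(C(=O)O)ccc2O1 | target

Total step count: 9. Longest linear sequence: 7 steps (steps 1, 2, 3, 4, 7, 8, 9); the aryne branch (steps 5, 6) joins at step 7.

Steps most likely to fail

1. Step 7 (Proposed new method). What may go wrong: retro-aldol fragmentation of alkoxide 13, silyl transfer from 12 to the alkoxide, proton or C-arylation quench of carbanion 15, or loss of chloride from 15 before ring closure. Fallback with known chemistry, setting out from 6 and coming back to the route at 18: the two bonds are made one after the other. Deprotonation of 6 with KN(SiMe3)2 (THF/DMF, 0 °C to rt) and nucleophilic aromatic substitution on commercial methyl 4-fluoro-3-iodobenzoate (fluoride para to the ester) would give the aryl ether methyl 3-iodo-4-{[(3S,6E)-1-[methoxy(methyl)amino]-3,7,11-trimethyl-1-oxododeca-6,10-dien-3-yl]oxy}benzoate F1. Iodine–magnesium exchange with i-PrMgCl·LiCl (THF, −40 °C), which tolerates the methyl ester, and intramolecular attack of the arylmagnesium on the Weinreb amide (Parham-type cyclisation) would form the same C4–C4a bond and give 18 after aqueous work-up, with no chlorine to remove.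

2. Step 8. What may go wrong: slow oxidative addition at the doubly ortho-substituted chloride, migration or reduction of the side-chain alkenes by palladium hydride, or ring opening of the chromanone at 80 °C. Fallback, setting out from 17 and coming back at 18: photochemical electron-transfer dechlorination without a metal hydride, using 10-phenylphenothiazine (5 mol %), Bu3N and HCO2H in MeCN under 380 nm light at rt. The excited organic photocatalyst reduces the electron-poor chloroarene, the radical anion loses chloride and the aryl radical takes up a hydrogen atom. This fallback makes no new compound (F0).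

3. Step 3. What may go wrong: loss of the transient β-hydroxy aldehyde 4 by dehydration or retro-aldol cleavage before it is oxidised further. Fallback, setting out from 2 and coming back at 6: the oxidation is done before the epoxide is opened, so that no free β-hydroxy aldehyde occurs. TEMPO/PhI(OAc)2 (MeCN/H2O) on 2 would give (2R,3S)-3-[(3E)-4,8-dimethylnona-3,7-dien-1-yl]-3-methyloxirane-2-carboxylic acid F2; Me3SiCHN2 (toluene/MeOH) would give methyl (2R,3S)-3-[(3E)-4,8-dimethylnona-3,7-dien-1-yl]-3-methyloxirane-2-carboxylate F3; SmI2 (THF/MeOH, −90 °C) should cleave the Cα–O bond of the α,β-epoxy ester and give methyl (3S,6E)-3-hydroxy-3,7,11-trimethyldodeca-6,10-dienoate F4 with the C3–O bond intact; i-PrMgCl with MeNHOMe·HCl (THF, −20 °C) would convert F4 into 6.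

Further compounds
F1 | step 7 | methyl 3-iodo-4-{[(3S,6E)-1-[methoxy(methyl)amino]-3,7,11-trimethyl-1-oxododeca-6,10-dien-3-yl]oxy}benzoate | CC(C)=CCC/C(C)=C/CC[C@@](C)(CC(=O)N(C)OC)Oc1ccc(C(=O)OC)cc1I
F0 | step 8 | none | none
F2 | step 3 | (2R,3S)-3-[(3E)-4,8-dimethylnona-3,7-dien-1-yl]-3-methyloxirane-2-carboxylic acid | CC(C)=CCC/C(C)=C/CC[C@]1(C)O[C@H]1C(=O)O
F3 | step 3 | methyl (2R,3S)-3-[(3E)-4,8-dimethylnona-3,7-dien-1-yl]-3-methyloxirane-2-carboxylate | CC(C)=CCC/C(C)=C/CC[C@]1(C)O[C@H]1C(=O)OC
F4 | step 3 | methyl (3S,6E)-3-hydroxy-3,7,11-trimethyldodeca-6,10-dienoate | CC(C)=CCC/C(C)=C/CC[C@](C)(O)CC(=O)OC
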